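**Plan**
- Enabling feature: ring B (the ring without methoxy) carries the cinnamoyl group at C1', OH at C2' and the ether oxygen at C4'. This is the oxygen pattern of a folded tetraketide with C6' at the aldehyde level, and its C4' oxygen can be held from the start as the aryl enol ether to C5' of ring A.
- Cuts, in retrosynthetic order: ring B C1'–C6' (aldol condensation and aromatisation); the bond from C1' to the ring B cinnamoyl carbonyl (enolate acylation); the C4'–O bond to ring A (oxa-Michael addition to an ynone); the ring A chalcone C=C (Claisen–Schmidt); the ring A C5–O bond (Elbs oxidation of paeonol).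
- Forward: ring A is made first as its chalcone phenol. The phenol adds to 6,6-diethoxyhex-3-yn-2-one, the methyl ketone is acylated with a cinnamoyl imidazolide to give the masked tetraketide, ring B closes last, and three MOM ethers are removed.
- Stereochemistry: there are no stereocentres. Both chalcone alkenes are E from condensations under thermodynamic control, and the E enol ether (C2' and C5' cis) comes from reversible phenoxide addition.

Key step: step 12

Remark: the 1,3-diketones 17 and 18 are written as diketo forms although the chelated enols should predominate. ArO stands for the ring A chalcone bound through its C5' oxygen, 2-methoxy-4-(methoxymethoxy)-5-[(E)-3-[4-(methoxymethoxy)phenyl]prop-2-enoyl]phenoxy.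

**Step 1**
Reactants: 1 4-hydroxybenzaldehyde
Product: 2 4-(methoxymethoxy)benzaldehyde
Conditions: MOMCl, K2CO3, acetone, 0 → 20 °C
Reagents that add atoms: chloromethyl methyl ether, COCCl
Why: Williamson-type O-alkylation of the phenoxide masks the phenol, which as a phenoxide would deactivate the aldehyde in the later condensations.

**Step 2**
Reactants: 3 paeonol
Product: 5 1-(2,5-dihydroxy-4-methoxyphenyl)ethanone, via aryl potassium sulfate 4 (not isolated)
Conditions: K2S2O8, 10% aq. KOH, 15 °C; then aq. HCl, 90 °C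
Reagents that add atoms: potassium peroxodisulfate, [K+].[K+].[O-]S(=O)(=O)OOS(=O)(=O)[O-]
Why: Elbs persulfate oxidation, in which the phenoxide is attacked by peroxodisulfate at C5, the free position para to the phenoxide oxygen, and the resulting aryl sulfate is hydrolysed by hot acid to the hydroquinone.

**Step 3**
Reactants: 5 1-(2,5-dihydroxy-4-methoxyphenyl)ethanone
Product: 6 1-[5-(allyloxy)-2-hydroxy-4-methoxyphenyl]ethanone
Conditions: allyl bromide (1.05 equiv), K2CO3, acetone, reflux, N2
Reagents that add atoms: allyl bromide, C=CCBr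
Why: Williamson etherification should take only the 5-OH, because the 2-OH is tied up in a hydrogen bond to the acetyl carbonyl and is not alkylated under carbonate conditions.

**Step 4**
Reactants: 6 1-[5-(allyloxy)-2-hydroxy-4-methoxyphenyl]ethanone
Product: 7 1-[5-(allyloxy)-4-methoxy-2-(methoxymethoxy)phenyl]ethanone
Conditions: NaH, MOMCl, DMF, 0 → 20 °C
Reagents that add atoms: chloromethyl methyl ether, COCCl
Why: full deprotonation of the chelated phenol by NaH allows Williamson-type O-alkylation with MOMCl, while the allyl ether is inert.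

**Step 5**
Reactants: 7 1-[5-(allyloxy)-4-methoxy-2-(methoxymethoxy)phenyl]ethanone; 2 4-(methoxymethoxy)benzaldehyde
Product: 8 (E)-1-[5-(allyloxy)-4-methoxy-2-(methoxymethoxy)phenyl]-3-[4-(methoxymethoxy)phenyl]prop-2-en-1-one
Conditions: KOH, EtOH–H2O, 20 °C
Reagents that add atoms: none
Why: Claisen–Schmidt condensation of the methyl ketone enolate with the non-enolisable aldehyde, whose E1cB dehydration should give the conjugated E enone under thermodynamic control, with MOM and allyl ethers stable to KOH.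

**Step 6**
Reactants: 8 (E)-1-[5-(allyloxy)-4-methoxy-2-(methoxymethoxy)phenyl]-3-[4-(methoxymethoxy)phenyl]prop-2-en-1-one
Product: 9 (E)-1-[5-hydroxy-4-methoxy-2-(methoxymethoxy)phenyl]-3-[4-(methoxymethoxy)phenyl]prop-2-en-1-one
Conditions: Pd(PPh3)4 (5 mol%), morpholine, THF, 20 °C
Reagents that add atoms: none
Why: Tsuji–Trost deallylation, in which zerovalent palladium ionises the allyl aryl ether to a π-allyl complex that morpholine traps, leaving the MOM ethers and the enone untouched.

**Step 7**
Reactants: 10 4,4-diethoxybut-1-yne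
Product: 12 6,6-diethoxyhex-3-yn-2-one, via lithium acetylide 11 (not isolated)
Conditions: n-BuLi, THF, −78 °C; then MeC(O)N(OMe)Me, −78 → 0 °C; aq. NH4Cl
Reagents that add atoms: N-methoxy-N-methylacetamide, CON(C)C(C)=O
Why: Weinreb ketone synthesis with a lithium acetylide, where the chelated tetrahedral intermediate prevents over-addition and the acetal is inert to the base.

**Step 8**
Reactants: 9 (E)-1-[5-hydroxy-4-methoxy-2-(methoxymethoxy)phenyl]-3-[4-(methoxymethoxy)phenyl]prop-2-en-1-one; 12 6,6-diethoxyhex-3-yn-2-one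
Product: 13 (E)-4-(ArO)-6,6-diethoxyhex-3-en-2-one
Conditions: K2CO3 (0.2 equiv), DMF, 0 → 20 °C
Reagents that add atoms: none
Why: base-catalysed oxa-Michael addition of the only free phenol to the ynone β-carbon, which being reversible should settle on the more stable E vinylogous ester (aryloxy trans to the acetyl group, C5' methylene cis to the carbonyl), as is usual for β-alkoxy enones.

**Step 9**
Reactants: 2 4-(methoxymethoxy)benzaldehyde
Product: 14 (E)-3-[4-(methoxymethoxy)phenyl]prop-2-enoic acid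
Conditions: malonic acid, pyridine, piperidine (cat.), 90 °C
Reagents that add atoms: malonic acid, OC(=O)CC(=O)O
Why: Knoevenagel–Doebner condensation with decarboxylation should give the E cinnamic acid, and the MOM ether is stable to the basic medium.

**Step 10**
Reactants: 14 (E)-3-[4-(methoxymethoxy)phenyl]prop-2-enoic acid
Product: 15 (E)-1-(imidazol-1-yl)-3-[4-(methoxymethoxy)phenyl]prop-2-en-1-one
Conditions: 1,1'-carbonyldiimidazole, CH2Cl2, 20 °C; cold water wash
Reagents that add atoms: 1,1'-carbonyldiimidazole, O=C(n1ccnc1)n1ccnc1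
Why: acyl imidazolide formation driven by loss of CO2 gives a neutral, isolable acyl donor without any acid that could cleave the MOM ether, and the wash removes the imidazole that would quench an enolate.

**Step 11**
Reactants: 13 (E)-4-(ArO)-6,6-diethoxyhex-3-en-2-one; 15 (E)-1-(imidazol-1-yl)-3-[4-(methoxymethoxy)phenyl]prop-2-en-1-one
Product: 17 masked tetraketide (1E,6E)-7-(ArO)-9,9-diethoxy-1-[4-(methoxymethoxy)phenyl]nona-1,6-diene-3,5-dione, via lithium enolate 16 (not isolated)
Conditions: LiN(SiMe3)2 (2.2 equiv), THF, −78 °C; then 15, −78 → −40 °C; aq. NH4Cl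
Reagents that add atoms: none
Why: kinetic deprotonation of a vinylogous ester occurs at the α' methyl group, and Claisen-type C-acylation of this enolate by the acyl imidazolide (the known route to β-alkoxy enone 1,3-diketones) should give the diketone, the second equivalent of base taking up its acidic proton.

**Step 12**
Reactants: 17 masked tetraketide (1E,6E)-7-(ArO)-9,9-diethoxy-1-[4-(methoxymethoxy)phenyl]nona-1,6-diene-3,5-dione
Product: 21 (E)-1-[5-[3-hydroxy-4-[(E)-3-[4-(methoxymethoxy)phenyl]prop-2-enoyl]phenoxy]-4-methoxy-2-(methoxymethoxy)phenyl]-3-[4-(methoxymethoxy)phenyl]prop-2-en-1-one, via free aldehyde 18 (not isolated), via aldol adduct 19 (not isolated), via cyclohexadienone 20 (not isolated)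
Conditions: 5% aq. (CO2H)2, THF, 20 °C; then Et3N (excess), 20 °C
Reagents that add atoms: none
Why: Aqueous oxalic acid should hydrolyse the diethyl acetal faster than the aryl MOM ethers or the vinylogous aryl ester and free the C6' aldehyde 18; Et3N then forms the diketone enolate, whose central carbon C1' adds to the aldehyde (19), water is lost by E1cB elimination (20) and a proton shift from C5' to the C2' oxygen gives the arene. The closest known reaction type is the intramolecular aldol (Knoevenagel) condensation and aromatisation of poly-β-carbonyl chains and their enol-ether-masked forms to resorcinol derivatives. Ring B closes by a 6-(enolexo)-exo-trig attack of C1' on C6', possible because the E enol ether holds C2' and C5' cis on the C3'=C4' bond. No stereocentre remains, the carbinol centres of 19 being lost on dehydration. The step needs carbon rather than oxygen cyclisation, since attack of the enol oxygen on C4' would expel the ring A phenoxide and give a 4-pyranone; the chelated cis-enol or enolate keeps that oxygen turned away from C4', the free aldehyde is the better electrophile, and anhydrous strong acid, which drives pyranone formation, is avoided. A tertiary amine is chosen so that no amine can displace the aryloxy group at C4'.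

**Step 13**
Reactants: 21 (E)-1-[5-[3-hydroxy-4-[(E)-3-[4-(methoxymethoxy)phenyl]prop-2-enoyl]phenoxy]-4-methoxy-2-(methoxymethoxy)phenyl]-3-[4-(methoxymethoxy)phenyl]prop-2-en-1-one
Product: 22 target
Conditions: 3 M aq. HCl, MeOH, 50 °C
Reagents that add atoms: none
Why: acid-catalysed acetal exchange with methanol should remove all three MOM ethers, and a short exposure at moderate temperature limits acid-induced cyclisation of the 2'-hydroxychalcones to flavanones.

**Compound list**
1 | 4-hydroxybenzaldehyde | O=Cc1ccc(O)cc1 | starting material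
2 | 4-(methoxymethoxy)benzaldehyde | COCOc1ccc(C=O)cc1 | intermediate
3 | paeonol, 1-(2-hydroxy-4-methoxyphenyl)ethanone | COc1ccc(C(C)=O)c(O)c1 | starting material
4 | potassium 5-acetyl-4-hydroxy-2-methoxyphenyl sulfate | COc1cc(O)c(C(C)=O)cc1OS(=O)(=O)[O-].[K+] | intermediate
5 | 1-(2,5-dihydroxy-4-methoxyphenyl)ethanone | COc1cc(O)c(C(C)=O)cc1O | intermediate
6 | 1-[5-(allyloxy)-2-hydroxy-4-methoxyphenyl]ethanone | COc1cc(O)c(C(C)=O)cc1OCC=C | intermediate
7 | 1-[5-(allyloxy)-4-methoxy-2-(methoxymethoxy)phenyl]ethanone | COCOc1cc(OC)c(OCC=C)cc1C(C)=O | intermediate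
8 | (E)-1-[5-(allyloxy)-4-methoxy-2-(methoxymethoxy)phenyl]-3-[4-(methoxymethoxy)phenyl]prop-2-en-1-one | COCOc1ccc(/C=C/C(=O)c2cc(OCC=C)c(OC)cc2OCOC)cc1 | intermediate
9 | (E)-1-[5-hydroxy-4-methoxy-2-(methoxymethoxy)phenyl]-3-[4-(methoxymethoxy)phenyl]prop-2-en-1-one | COCOc1ccc(/C=C/C(=O)c2cc(O)c(OC)cc2OCOC)cc1 | intermediate
10 | 4,4-diethoxybut-1-yne | CCOC(OCC)CC#C | starting material
11 | (4,4-diethoxybut-1-yn-1-yl)lithium | CCOC(OCC)CC#C[Li] | intermediate
12 | 6,6-diethoxyhex-3-yn-2-one | CCOC(OCC)CC#CC(C)=O | intermediate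
13 | (E)-4-(ArO)-6,6-diethoxyhex-3-en-2-one | CCOC(OCC)C/C(Oc1cc(C(=O)/C=C/c2ccc(OCOC)cc2)c(OCOC)cc1OC)=C\C(C)=O | intermediate
14 | (E)-3-[4-(methoxymethoxy)phenyl]prop-2-enoic acid | COCOc1ccc(/C=C/C(=O)O)cc1 | intermediate
15 | (E)-1-(imidazol-1-yl)-3-[4-(methoxymethoxy)phenyl]prop-2-en-1-one | COCOc1ccc(/C=C/C(=O)n2ccnc2)cc1 | intermediate
16 | lithium (E)-4-(ArO)-6,6-diethoxyhexa-1,3-dien-2-olate | CCOC(OCC)C/C(Oc1cc(C(=O)/C=C/c2ccc(OCOC)cc2)c(OCOC)cc1OC)=C\C(=C)O[Li] | intermediate
17 | (1E,6E)-7-(ArO)-9,9-diethoxy-1-[4-(methoxymethoxy)phenyl]nona-1,6-diene-3,5-dione | CCOC(OCC)C/C(Oc1cc(C(=O)/C=C/c2ccc(OCOC)cc2)c(OCOC)cc1OC)=C\C(=O)CC(=O)/C=C/c1ccc(OCOC)cc1 | intermediate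
18 | (3E,8E)-3-(ArO)-9-[4-(methoxymethoxy)phenyl]-5,7-dioxonona-3,8-dienal | O=CC/C(Oc1cc(C(=O)/C=C/c2ccc(OCOC)cc2)c(OCOC)cc1OC)=C\C(=O)CC(=O)/C=C/c1ccc(OCOC)cc1 | intermediate
19 | 3-(ArO)-5-hydroxy-6-[(E)-3-[4-(methoxymethoxy)phenyl]prop-2-enoyl]cyclohex-2-en-1-one, mixture of diastereomers | O=C1C=C(Oc2cc(C(=O)/C=C/c3ccc(OCOC)cc3)c(OCOC)cc2OC)CC(O)C1C(=O)/C=C/c1ccc(OCOC)cc1 | intermediate
20 | 3-(ArO)-6-[(E)-3-[4-(methoxymethoxy)phenyl]prop-2-enoyl]cyclohexa-2,5-dien-1-one | O=C1C=C(Oc2cc(C(=O)/C=C/c3ccc(OCOC)cc3)c(OCOC)cc2OC)CC=C1C(=O)/C=C/c1ccc(OCOC)cc1 | intermediate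
21 | (E)-1-[5-[3-hydroxy-4-[(E)-3-[4-(methoxymethoxy)phenyl]prop-2-enoyl]phenoxy]-4-methoxy-2-(methoxymethoxy)phenyl]-3-[4-(methoxymethoxy)phenyl]prop-2-en-1-one | COCOc1ccc(/C=C/C(=O)c2cc(Oc3ccc(C(=O)/C=C/c4ccc(OCOC)cc4)c(O)c3)c(OC)cc2OCOC)cc1 | intermediate
22 | (E)-1-[2-hydroxy-5-[3-hydroxy-4-[(E)-3-(4-hydroxyphenyl)prop-2-enoyl]phenoxy]-4-methoxyphenyl]-3-(4-hydroxyphenyl)prop-2-en-1-one | COc1cc(O)c(C(=O)/C=C/c2ccc(O)cc2)cc1Oc1ccc(C(=O)/C=C/c2ccc(O)cc2)c(O)c1 | target

**Step count and risks**
Total steps: 13. Longest linear sequence: 9 steps (steps 2, 3, 4, 5, 6, 8, 11, 12, 13 from paeonol).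

Steps most likely to fail:

1. Step 12. The diketone enol oxygen may close onto C4' and expel the ring A phenol (pyranone formation), or the aryl enol ether may hydrolyse while the acetal is being cleaved. The fallback sets out from 5 and returns at 22; it buys ring B as an arene and makes the diaryl ether by nucleophilic aromatic substitution. Commercial 4'-fluoro-2'-hydroxyacetophenone is protected (NaH, MOMCl, DMF) as 1-[4-fluoro-2-(methoxymethoxy)phenyl]ethanone F1. The non-chelated 5-phenoxide of 5 displaces the fluoride para to the acetyl group (K2CO3, DMSO, 90 °C, argon) to give 1-[5-[4-acetyl-3-(methoxymethoxy)phenoxy]-2-hydroxy-4-methoxyphenyl]ethanone F2. A double Claisen–Schmidt condensation with 2 (KOH, EtOH) should give the bis-chalcone (E)-1-[2-hydroxy-4-methoxy-5-[3-(methoxymethoxy)-4-[(E)-3-[4-(methoxymethoxy)phenyl]prop-2-enoyl]phenoxy]phenyl]-3-[4-(methoxymethoxy)phenyl]prop-2-en-1-one F3. Aqueous HCl in MeOH then removes the three MOM groups to reach 22.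

2. Step 11. Proton transfer from the acidic product to unreacted enolate, O-acylation or double acylation, and conjugate addition of the enolate to a chalcone may erode the acylation. The fallback sets out from 13 and returns at 17; it forms the same C–C bond by aldol addition and then adjusts the oxidation level. Aldehyde 2 is homologated with Ph3P=CHCHO (toluene, 80 °C) to (E)-3-[4-(methoxymethoxy)phenyl]prop-2-enal F4. Enolate 16, made from 13 with 1.1 equiv of LiN(SiMe3)2 at −78 °C, adds to F4 to give the non-acidic β-hydroxy ketone (1E,6E)-7-(ArO)-9,9-diethoxy-3-hydroxy-1-[4-(methoxymethoxy)phenyl]nona-1,6-dien-5-one F5. Dess–Martin periodinane buffered with NaHCO3 oxidises the allylic alcohol to 17.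

3. Step 8. Base-induced isomerisation of the ynone to an allenyl ketone with loss of ethanol, oligomerisation, or unselective formation of the enol ether geometry may spoil the addition. The fallback sets out from 9 and returns at 17; it uses an ynoate as the acceptor and completes the chain from the acid side. Acetylide 11 is trapped with allyl chloroformate to give allyl 5,5-diethoxypent-2-ynoate F6. Phenol 9 adds to it (K2CO3, DMF) to give allyl (E)-3-(ArO)-5,5-diethoxypent-2-enoate F7. Pd(PPh3)4 with sodium 2-ethylhexanoate frees (E)-3-(ArO)-5,5-diethoxypent-2-enoic acid F8. 1-(Methylsulfonyl)benzotriazole and Et3N convert it into the N-acylbenzotriazole (E)-3-(ArO)-1-(benzotriazol-1-yl)-5,5-diethoxypent-2-en-1-one F9. Soft enolisation with MgBr2·OEt2 and i-Pr2NEt in CH2Cl2 of (E)-4-[4-(methoxymethoxy)phenyl]but-3-en-2-one F10 (from commercial 4-(4-hydroxyphenyl)but-3-en-2-one, MOMCl, K2CO3), followed by C-acylation with F9, gives 17.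

**Further compounds**
F1 | step 12 | 1-[4-fluoro-2-(methoxymethoxy)phenyl]ethanone | COCOc1cc(F)ccc1C(C)=O
F2 | step 12 | 1-[5-[4-acetyl-3-(methoxymethoxy)phenoxy]-2-hydroxy-4-methoxyphenyl]ethanone | COc1cc(O)c(C(C)=O)cc1Oc1ccc(C(C)=O)c(OCOC)c1
F3 | step 12 | (E)-1-[2-hydroxy-4-methoxy-5-[3-(methoxymethoxy)-4-[(E)-3-[4-(methoxymethoxy)phenyl]prop-2-enoyl]phenoxy]phenyl]-3-[4-(methoxymethoxy)phenyl]prop-2-en-1-one | COCOc1ccc(/C=C/C(=O)c2cc(Oc3ccc(C(=O)/C=C/c4ccc(OCOC)cc4)c(OCOC)c3)c(OC)cc2O)cc1
F4 | step 11 | (E)-3-[4-(methoxymethoxy)phenyl]prop-2-enal | COCOc1ccc(/C=C/C=O)cc1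
F5 | step 11 | (1E,6E)-7-(ArO)-9,9-diethoxy-3-hydroxy-1-[4-(methoxymethoxy)phenyl]nona-1,6-dien-5-one, racemic | CCOC(OCC)C/C(Oc1cc(C(=O)/C=C/c2ccc(OCOC)cc2)c(OCOC)cc1OC)=C\C(=O)CC(O)/C=C/c1ccc(OCOC)cc1
F6 | step 8 | allyl 5,5-diethoxypent-2-ynoate | CCOC(OCC)CC#CC(=O)OCC=C
F7 | step 8 | allyl (E)-3-(ArO)-5,5-diethoxypent-2-enoate | CCOC(OCC)C/C(Oc1cc(C(=O)/C=C/c2ccc(OCOC)cc2)c(OCOC)cc1OC)=C\C(=O)OCC=C
F8 | step 8 | (E)-3-(ArO)-5,5-diethoxypent-2-enoic acid | CCOC(OCC)C/C(Oc1cc(C(=O)/C=C/c2ccc(OCOC)cc2)c(OCOC)cc1OC)=C\C(=O)O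
F9 | step 8 | (E)-3-(ArO)-1-(benzotriazol-1-yl)-5,5-diethoxypent-2-en-1-one | CCOC(OCC)C/C(Oc1cc(C(=O)/C=C/c2ccc(OCOC)cc2)c(OCOC)cc1OC)=C\C(=O)n1nnc2ccccc21
F10 | step 8 | (E)-4-[4-(methoxymethoxy)phenyl]but-3-en-2-one | COCOc1ccc(/C=C/C(C)=O)cc1
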